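**Plan**

1. Retrosynthetic cuts, in order: the C2 O-methyl group and the C1 carbonyl (back to a C1 silyloxy ketone); then, in one operation, C3–C4, O–C2′ and C3–N, which opens rings C and D to an ortho-acetyl aryl propargyl silyl ether plus 1-pyrroline N-oxide (ring E); then the acetyl C–CH3 bond (back to a nitrile), the C1–C2 bond (methyl ester + silylacetylene) and ring B (C4a–C10a and C9–C8a, back to (3,5-dimethoxyphenyl)acetonitrile + dimethyl butynedioate).
2. Forward order: ring B is annulated onto ring A (Michael addition, Friedel–Crafts acylation); the C2–C3 unit is joined at the ester as an alkyne; the nitrile becomes the C4 acetyl group; rings C and D then close together while the nitrone delivers ring E; oxidation at C1, O-methylation and deallylation finish.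
3. Enabling feature: ring D is an oxazolidine whose O–C4–C3–N unit, with the aminal carbon C2′ between N and O, is the retron of an azomethine ylide adding across a C=O group. The oxygen on C2 marks the carbonyl that stabilises the ylide, and C4 and the C1–C2–C3 chain sit ortho on ring B, so the cycloaddition is intramolecular and closes ring C.
4. Stereochemistry: a temporary C1 carbinol stereocenter (asymmetric transfer hydrogenation of an ynone) steers the cycloaddition that creates C4 (R) and is then erased by oxidation to the C1 ketone; the aminal carbon C2′ (S) is settled by thermodynamic equilibration of the N,O-acetal.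
5. Locants: phenanthrene numbering for rings A–C (C1 ketone, C2 OMe, C3 N, C4 Me/O, C9 C=O, C10 CH2, C6 OMe, C8 OH); ring D = oxazolidine, ring E = pyrrolidine, C2′ = aminal carbon. Naphthalene intermediates carry their own systematic names.

Key step: step 10

Remark (assumption): the target is taken in the ring-B keto form that is drawn (10H-phenanthren-9-one with the peri O–H···O=C bond). The 9-hydroxy (naphthol) form set free in the last step is its prototropic tautomer, and the two are expected to interconvert.

**Route**

Step 1
Reactants: 1 (3,5-dimethoxyphenyl)acetonitrile; 2 dimethyl but-2-ynedioate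
Product: 3 dimethyl 2-[cyano(3,5-dimethoxyphenyl)methylidene]butanedioate (E/Z mixture, used as such)
Conditions: DBU (10 mol %), MeCN, 0 °C to rt
Reagents that add atoms: none
Why: Base-catalysed Michael addition of the benzylic nitrile carbanion to the alkynoate followed by prototropic shift of the double bond into conjugation; either alkene isomer or tautomer converges in step 2, so no geometry needs to be controlled.

Step 2
Reactants: 3 dimethyl 2-[cyano(3,5-dimethoxyphenyl)methylidene]butanedioate
Product: 4 methyl 1-cyano-4-hydroxy-5,7-dimethoxynaphthalene-2-carboxylate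
Conditions: P2O5 in MeSO3H (1:10 w/w), 40 °C; then ice–water
Reagents that add atoms: none
Why: Intramolecular Friedel–Crafts acylation by the saturated ester at the ring position ortho/para to the two methoxy groups (both such positions are equivalent) and enolisation to the naphthol, the ring closure of the Stobbe naphthol synthesis run directly on the ester.

Step 3
Reactants: 4 methyl 1-cyano-4-hydroxy-5,7-dimethoxynaphthalene-2-carboxylate
Product: 5 methyl 1-cyano-4,5-dihydroxy-7-methoxynaphthalene-2-carboxylate
Conditions: BCl3 (2.2 equiv), CH2Cl2, −78 °C to 0 °C; then H2O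
Reagents that add atoms: none
Why: Chelation-directed ether cleavage, in which the aryloxyboron dichloride formed at the naphthol oxygen reaches only the peri methoxy group, so the remote 7-methoxy group and the methyl ester should survive.

Step 4
Reactants: 5 methyl 1-cyano-4,5-dihydroxy-7-methoxynaphthalene-2-carboxylate
Product: 6 methyl 4,5-bis(allyloxy)-1-cyano-7-methoxynaphthalene-2-carboxylate
Conditions: allyl bromide (3 equiv), K2CO3, DMF, 50 °C
Reagents that add atoms: allyl bromide, C=CCBr
Why: Williamson ether synthesis on both peri phenols, giving a protecting group that tolerates organolithium reagents, fluoride, oxidation and alkylation and is removed at the end without acid or hydrogen.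

Step 5
Reactants: 6 methyl 4,5-bis(allyloxy)-1-cyano-7-methoxynaphthalene-2-carboxylate
Product: 7 4,5-bis(allyloxy)-7-methoxy-2-[3-(trimethylsilyl)prop-2-ynoyl]naphthalene-1-carbonitrile
Conditions: ethynyltrimethylsilane, n-BuLi, THF, −78 °C; BF3·OEt2; then 6, −78 °C; aq. NH4Cl
Reagents that add atoms: lithium (trimethylsilyl)acetylide, [Li]C#C[Si](C)(C)C (from ethynyltrimethylsilane, C#C[Si](C)(C)C, and n-BuLi)
Why: BF3-mediated acylation of a lithium acetylide by an ester, which stops at the ynone because the tetrahedral adduct persists at −78 °C, while the nitrile is inert at this temperature.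

Step 6
Reactants: 7 4,5-bis(allyloxy)-7-methoxy-2-[3-(trimethylsilyl)prop-2-ynoyl]naphthalene-1-carbonitrile
Product: 8 4,5-bis(allyloxy)-2-[(1R)-1-hydroxy-3-(trimethylsilyl)prop-2-yn-1-yl]-7-methoxynaphthalene-1-carbonitrile
Conditions: Ru[(R,R)-TsNCH(Ph)CH(Ph)NH](p-cymene) (2 mol %), i-PrOH, rt
Reagents that add atoms: none
Why: Noyori asymmetric transfer hydrogenation of an alkynyl ketone, in which the alkyne should take the place usually held by the aryl group (the doubly ortho-substituted naphthyl cannot lie coplanar with the carbonyl), so the (R,R) ligand should deliver hydride to the face that gives the (R)-carbinol.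

Step 7
Reactants: 8 4,5-bis(allyloxy)-2-[(1R)-1-hydroxy-3-(trimethylsilyl)prop-2-yn-1-yl]-7-methoxynaphthalene-1-carbonitrile
Product: 10 4,5-bis(allyloxy)-2-[(1S)-1-(tert-butyldimethylsilyloxy)prop-2-yn-1-yl]-7-methoxynaphthalene-1-carbonitrile, via bis-silyl compound 9 (not isolated)
Conditions: TBSCl, imidazole, DMF, rt; then K2CO3 (cat.), MeOH, rt (same flask)
Reagents that add atoms: tert-butyldimethylsilyl chloride, CC(C)(C)[Si](C)(C)Cl
Why: Silylation of the secondary alcohol followed by methanolysis of the alkynyl C–Si bond, which is far more labile to carbonate in methanol than the O-silyl ether; the descriptor changes from R to S only because the priority order of alkynyl and aryl changes, not the geometry.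

Step 8
Reactants: 10 4,5-bis(allyloxy)-2-[(1S)-1-(tert-butyldimethylsilyloxy)prop-2-yn-1-yl]-7-methoxynaphthalene-1-carbonitrile
Product: 11 1-{4,5-bis(allyloxy)-2-[(1S)-1-(tert-butyldimethylsilyloxy)prop-2-yn-1-yl]-7-methoxynaphthalen-1-yl}ethan-1-one
Conditions: MeLi (3 equiv), THF, −78 °C to 0 °C; then 1 M aq. HCl, THF, 0 °C to rt
Reagents that add atoms: methyllithium, [Li]C; water, O
Why: Addition of methyllithium to the nitrile (one equivalent is first consumed by the alkyne C–H) gives an N-lithio ketimine that cannot add a second equivalent and is hydrolysed to the methyl ketone on acidic work-up, so the ketone appears only after all carbonyl-intolerant steps are done.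

Step 9
Reactants: 12 pyrrolidine
Product: 13 3,4-dihydro-2H-pyrrole 1-oxide (1-pyrroline N-oxide)
Conditions: Na2WO4·2H2O (4 mol %), 30 % aq. H2O2 (2.2 equiv), MeOH, 0 °C to rt
Reagents that add atoms: hydrogen peroxide, OO
Why: Tungstate-catalysed oxidation of a secondary amine through the hydroxylamine to the cyclic nitrone, a standard preparation of this reagent.

Step 10
Reactants: 11 1-{4,5-bis(allyloxy)-2-[(1S)-1-(tert-butyldimethylsilyloxy)prop-2-yn-1-yl]-7-methoxynaphthalen-1-yl}ethan-1-one; 13 3,4-dihydro-2H-pyrrole 1-oxide
Product: 16 (1R,3R,4R,2′R)-pentacyclic silyloxy ketone (rings A–E; C1 OTBS; C2 C=O; C3 H; C4 CH3; 8,9-bis(allyloxy); 6-OMe), via 1-pyrroline 14 (not isolated), via azomethine ylide 15 (not isolated)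
Conditions: Ph3PAuNTf2 (5 mol %), 13 (1.1 equiv, slow addition), 4 Å molecular sieves, ClCH2CH2Cl, rt
Reagents that add atoms: none
Why: Proposed new method: the monovalent gold catalyst activates the terminal alkyne, the nitrone oxygen adds to its internal carbon (the future C2), and N–O cleavage leaves a gold carbenoid at the terminal carbon (the future C3) next to the liberated 1-pyrroline 14, whose nitrogen captures it and releases the acyl-stabilised azomethine ylide 15; the closest known reactions are gold-catalysed nitrone–alkyne redox cascades with tethered nitrones, which end in an azomethine ylide cycloaddition, and the (3+2) addition of azomethine ylides to C=O groups to give oxazolidines. Ylide 15 adds across the ortho acetyl C=O: the C3–C4 bond closes ring C (6-exo-trig attack of the ylide carbon through a four-atom tether) and the O–C2′ bond closes ring D as the second bond of the same (3+2) event (5-endo closure on the iminium carbon), while ring E arrives intact with the nitrone. C4 should be controlled by the C1 silyloxy stereocenter: only the S-shaped ylide (acyl carbon syn to the iminium C–H) lets the tether reach the ketone with cis fusion of rings C and D, the C1–H then lies in the enolate plane and the OTBS group covers one face, so the ketone adds anti to it and the configuration set in step 6 should give (4R) with the methyl group cis to OTBS. C3 follows from the cis ring fusion and C2′ from suprafacial addition across the ylide; both are provisional, because C3 becomes sp2 and C2′ is equilibrated in step 12, and any C4 diastereomer is to be removed by chromatography here so that the enantiomeric purity of 8 is carried on. The step needs capture of the carbenoid by the imine nitrogen in preference to the naphthalene C–H ortho to the side chain, the acetyl oxygen and a second oxygen transfer; it relies on release of the imine at the metal, on the nucleophilicity of its sp2 nitrogen and on slow addition of one equivalent of nitrone, and the ortho ketone is the only π-bond within reach of the ylide.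

Step 11
Reactants: 16 (1R,3R,4R,2′R)-pentacyclic silyloxy ketone
Product: 17 (1R,3R,4R,2′R)-pentacyclic α-hydroxy ketone (C1 OH; C2 C=O)
Conditions: TBAF, AcOH (1:1), THF, 0 °C
Reagents that add atoms: none
Why: Fluoride cleavage of the silyl ether, buffered with acetic acid so that the β-alkoxy ketone neither enolises nor opens by retro-aldol reaction.

Step 12
Reactants: 17 (1R,3R,4R,2′R)-pentacyclic α-hydroxy ketone
Product: 19 (4R,2′S)-8,9-bis(allyloxy)-2-hydroxy-6-methoxy-4-methyl enaminone (C1 C=O; C2 OH; C2=C3; N on C3; rings D and E in place), via 1,2-diketone 18 (not isolated)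
Conditions: DMP (1.3 equiv), CH2Cl2, 0 °C to rt; then AcOH, 40 °C
Reagents that add atoms: none
Why: Dess–Martin oxidation of the acyloin gives the 1,2-diketone, which enolises toward C3 to the conjugated 3-amino-2-hydroxy enone (diosphenol); under the acetic acid set free the N,O-acetal can open and reclose through the iminium ion at the diketone stage, so C2′ should settle in the more stable configuration in which its hydrogen, not the pyrrolidine methylene, is syn to the pseudoaxial C4 methyl group across the ring oxygen, while C4 itself is not touched.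

Step 13
Reactants: 19 (4R,2′S)-8,9-bis(allyloxy)-2-hydroxy-6-methoxy-4-methyl enaminone
Product: 20 (4R,2′S)-8,9-bis(allyloxy)-2,6-dimethoxy-4-methyl enaminone (2-O-methyl ether of 19)
Conditions: MeI, K2CO3, acetone, rt
Reagents that add atoms: iodomethane, CI
Why: Williamson O-alkylation of the acidic diosphenol hydroxyl, the only site open because C3 carries no hydrogen, the vinylogous amide nitrogen is not nucleophilic and both phenols are still allylated.

Step 14
Reactants: 20 (4R,2′S)-8,9-bis(allyloxy)-2,6-dimethoxy-4-methyl enaminone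
Product: 22 target CNP0528850.1 (4R,2′S; 8-hydroxy; 2,6-dimethoxy; C1 and C9 ketones; C10 CH2), via 9-hydroxy tautomer 21 (not isolated)
Conditions: Pd(PPh3)4 (5 mol %), K2CO3, MeOH (degassed), rt
Reagents that add atoms: none
Why: Tsuji–Trost-type deallylation of both aryl allyl ethers by zerovalent palladium with methanol as allyl acceptor, after which the liberated 9-naphthol should tautomerise to the peri-hydrogen-bonded 10H-phenanthren-9-one form of the target; neither stereocenter is involved.

**Compound list**

1 | (3,5-dimethoxyphenyl)acetonitrile | N#CCc1cc(OC)cc(OC)c1 | starting material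
2 | dimethyl but-2-ynedioate (dimethyl acetylenedicarboxylate) | COC(=O)C#CC(=O)OC | starting material
3 | dimethyl 2-[cyano(3,5-dimethoxyphenyl)methylidene]butanedioate (E/Z mixture, geometry not defined; in equilibrium with the 2-[cyano(aryl)methyl]but-2-enedioate tautomer) | COC(=O)CC(C(=O)OC)=C(C#N)c1cc(OC)cc(OC)c1 | intermediate
4 | methyl 1-cyano-4-hydroxy-5,7-dimethoxynaphthalene-2-carboxylate | COC(=O)c1cc(O)c2c(OC)cc(OC)cc2c1C#N | intermediate
5 | methyl 1-cyano-4,5-dihydroxy-7-methoxynaphthalene-2-carboxylate | COC(=O)c1cc(O)c2c(O)cc(OC)cc2c1C#N | intermediate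
6 | methyl 4,5-bis(allyloxy)-1-cyano-7-methoxynaphthalene-2-carboxylate | COC(=O)c1cc(OCC=C)c2c(OCC=C)cc(OC)cc2c1C#N | intermediate
7 | 4,5-bis(allyloxy)-7-methoxy-2-[3-(trimethylsilyl)prop-2-ynoyl]naphthalene-1-carbonitrile | C[Si](C)(C)C#CC(=O)c1cc(OCC=C)c2c(OCC=C)cc(OC)cc2c1C#N | intermediate
8 | 4,5-bis(allyloxy)-2-[(1R)-1-hydroxy-3-(trimethylsilyl)prop-2-yn-1-yl]-7-methoxynaphthalene-1-carbonitrile | C[Si](C)(C)C#C[C@H](O)c1cc(OCC=C)c2c(OCC=C)cc(OC)cc2c1C#N | intermediate
9 | 4,5-bis(allyloxy)-2-[(1R)-1-(tert-butyldimethylsilyloxy)-3-(trimethylsilyl)prop-2-yn-1-yl]-7-methoxynaphthalene-1-carbonitrile (not isolated) | C[Si](C)(C)C#C[C@H](O[Si](C)(C)C(C)(C)C)c1cc(OCC=C)c2c(OCC=C)cc(OC)cc2c1C#N | intermediate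
10 | 4,5-bis(allyloxy)-2-[(1S)-1-(tert-butyldimethylsilyloxy)prop-2-yn-1-yl]-7-methoxynaphthalene-1-carbonitrile | C#C[C@H](O[Si](C)(C)C(C)(C)C)c1cc(OCC=C)c2c(OCC=C)cc(OC)cc2c1C#N | intermediate
11 | 1-{4,5-bis(allyloxy)-2-[(1S)-1-(tert-butyldimethylsilyloxy)prop-2-yn-1-yl]-7-methoxynaphthalen-1-yl}ethan-1-one | C#C[C@H](O[Si](C)(C)C(C)(C)C)c1cc(OCC=C)c2c(OCC=C)cc(OC)cc2c1C(C)=O | intermediate
12 | pyrrolidine | C1CCNC1 | starting material
13 | 3,4-dihydro-2H-pyrrole 1-oxide (1-pyrroline N-oxide) | [O-][N+]1=CCCC1 | intermediate
14 | 3,4-dihydro-2H-pyrrole (1-pyrroline) (not isolated) | C1=NCCC1 | intermediate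
15 | azomethine ylide: 1-{(3R)-3-[1-acetyl-4,5-bis(allyloxy)-7-methoxynaphthalen-2-yl]-3-(tert-butyldimethylsilyloxy)-2-oxopropan-1-id-1-yl}-3,4-dihydro-2H-pyrrol-1-ium (not isolated) | [CH-]([N+]1=CCCC1)C(=O)[C@H](O[Si](C)(C)C(C)(C)C)c1cc(OCC=C)c2c(OCC=C)cc(OC)cc2c1C(C)=O | intermediate
16 | (1R,3R,4R,2′R)-8,9-bis(allyloxy)-1-(tert-butyldimethylsilyloxy)-6-methoxy-4-methyl-3,4-dihydrophenanthren-2(1H)-one with ring D cis-fused (N on C3, O on C4) and ring E fused at N–C2′; C1–OTBS, C3–H and C4–CH3 on one face of ring C; C2′–H anti to C4–CH3 | O=C1[C@H](O[Si](C)(C)C(C)(C)C)c2cc(OCC=C)c3c(OCC=C)cc(OC)cc3c2[C@@]2(C)O[C@@H]3CCCN3[C@@H]12 | intermediate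
17 | (1R,3R,4R,2′R)-1-hydroxy analogue of 16 (C1 OH, C2 C=O) | O=C1[C@H](O)c2cc(OCC=C)c3c(OCC=C)cc(OC)cc3c2[C@@]2(C)O[C@@H]3CCCN3[C@@H]12 | intermediate
18 | (3R,4R,2′R)-1,2-diketone (C1 and C2 both C=O; C3–H) (not isolated) | O=C1C(=O)c2cc(OCC=C)c3c(OCC=C)cc(OC)cc3c2[C@@]2(C)O[C@@H]3CCCN3[C@@H]12 | intermediate
19 | (4R,2′S)-8,9-bis(allyloxy)-2-hydroxy-6-methoxy-4-methylphenanthren-1(4H)-one with N on C3 (C2=C3 enaminone), ring D oxygen on C4 and ring E at N–C2′; C2′–H and C4–CH3 on the same face of ring D | OC1=C2N3CCC[C@@H]3O[C@]2(C)c2c(C1=O)cc(OCC=C)c1c(OCC=C)cc(OC)cc21 | intermediate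
20 | 2-O-methyl ether of 19 (4R,2′S) | COC1=C2N3CCC[C@@H]3O[C@]2(C)c2c(C1=O)cc(OCC=C)c1c(OCC=C)cc(OC)cc21 | intermediate
21 | 8,9-dihydroxy (ring B naphthol) tautomer of the target (4R,2′S) (not isolated) | COC1=C2N3CCC[C@@H]3O[C@]2(C)c2c(C1=O)cc(O)c1c(O)cc(OC)cc21 | intermediate
22 | CNP0528850.1: (4R,2′S)-8-hydroxy-2,6-dimethoxy-4-methyl-10H-phenanthrene-1,9-dione with N on C3, ring D oxygen on C4 and ring E at N–C2′ | COC1=C2N3CCC[C@@H]3O[C@]2(C)C2=C(CC(=O)c3c(O)cc(OC)cc32)C1=O | target

**Totals**

Total step count: 14.
Longest linear sequence: 13 steps (steps 1–8 and 10–14; step 9 is a one-step branch).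

**Steps most likely to fail**

1. Step 10 (Proposed new method). The gold carbenoid may be consumed before the liberated imine reaches it: by Friedel–Crafts closure onto the electron-rich naphthalene position ortho to the side chain, by addition of the acetyl oxygen to the activated alkyne, or by a second oxygen transfer. Separately, facial discrimination by the silyloxy group may be low or of the opposite sense. The fallback uses known reaction types only and sets out from alkyne 11. Silver-catalysed bromination of the terminal alkyne (NBS, AgNO3 cat., acetone) would give the 1-bromoalkyne F1. Hydration of the haloalkyne (Ph3PAuNTf2 cat., H2O, 1,4-dioxane; the ortho acetyl group can only assist, since its participation leads to the same ketone) would give the bromomethyl ketone F2. N-Alkylation of 1-pyrroline 14 (here prepared separately from pyrrolidine 12 with Na2S2O8, AgNO3 cat., aq. NaOH) in MeCN would give the pyrrolinium bromide F3. Et3N would deprotonate F3 to ylide 15, which comes back to the route at cycloadduct 16. In this stepwise form the cycloaddition can also be held under equilibrating conditions if kinetic selectivity is poor, and the (S,S) catalyst in step 6 gives the antipodal carbinol if the sense of induction is opposite.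

2. Step 8. Addition to the doubly ortho-flanked nitrile may be slow, so that deprotonation at the propargylic carbon (loss of configuration) competes, and the hindered ketimine may resist hydrolysis under conditions the silyl ether tolerates. The fallback sets out from nitrile 10. DIBAL-H (toluene, −78 °C, dilute acid work-up) would give the aldehyde F4, whose aldimine precursor hydrolyses easily. MeMgBr (THF, 0 °C) would give the secondary alcohol F5 as a mixture at the new carbinol carbon. Dess–Martin oxidation would return to ketone 11.

3. Step 2. In the strongly acidic medium the nitrile may be hydrated, or the electron-rich arene and the acrylate may oligomerise, faster than the ester acylates the ring. The fallback sets out from diester 3. LiOH (1 equiv, THF/H2O, 0 °C) would saponify the unconjugated ester to the half-acid F6. Ac2O/NaOAc (reflux) would close ring B through the mixed anhydride to the naphthyl acetate F7, the classical Stobbe cyclisation. K2CO3 in MeOH would return naphthol 4.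

**Further compounds**

F1 | step 10 | 1-{4,5-bis(allyloxy)-2-[(1R)-3-bromo-1-(tert-butyldimethylsilyloxy)prop-2-yn-1-yl]-7-methoxynaphthalen-1-yl}ethan-1-one | BrC#C[C@H](O[Si](C)(C)C(C)(C)C)c1cc(OCC=C)c2c(OCC=C)cc(OC)cc2c1C(C)=O
F2 | step 10 | (1R)-1-[1-acetyl-4,5-bis(allyloxy)-7-methoxynaphthalen-2-yl]-3-bromo-1-(tert-butyldimethylsilyloxy)propan-2-one | BrCC(=O)[C@H](O[Si](C)(C)C(C)(C)C)c1cc(OCC=C)c2c(OCC=C)cc(OC)cc2c1C(C)=O
F3 | step 10 | 1-{(3R)-3-[1-acetyl-4,5-bis(allyloxy)-7-methoxynaphthalen-2-yl]-3-(tert-butyldimethylsilyloxy)-2-oxopropyl}-3,4-dihydro-2H-pyrrol-1-ium bromide | [Br-].O=C(C[N+]1=CCCC1)[C@H](O[Si](C)(C)C(C)(C)C)c1cc(OCC=C)c2c(OCC=C)cc(OC)cc2c1C(C)=O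
F4 | step 8 | 4,5-bis(allyloxy)-2-[(1S)-1-(tert-butyldimethylsilyloxy)prop-2-yn-1-yl]-7-methoxynaphthalene-1-carbaldehyde | C#C[C@H](O[Si](C)(C)C(C)(C)C)c1cc(OCC=C)c2c(OCC=C)cc(OC)cc2c1C=O
F5 | step 8 | 1-{4,5-bis(allyloxy)-2-[(1S)-1-(tert-butyldimethylsilyloxy)prop-2-yn-1-yl]-7-methoxynaphthalen-1-yl}ethan-1-ol (mixture at the new carbinol carbon) | C#C[C@H](O[Si](C)(C)C(C)(C)C)c1cc(OCC=C)c2c(OCC=C)cc(OC)cc2c1C(C)O
F6 | step 2 | 4-cyano-4-(3,5-dimethoxyphenyl)-3-(methoxycarbonyl)but-3-enoic acid (E/Z mixture) | COC(=O)C(CC(O)=O)=C(C#N)c1cc(OC)cc(OC)c1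
F7 | step 2 | methyl 4-acetoxy-1-cyano-5,7-dimethoxynaphthalene-2-carboxylate | COC(=O)c1cc(OC(C)=O)c2c(OC)cc(OC)cc2c1C#N
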